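The whole plan hinges on disconnecting ring B across its C8=C9 double bond. That olefin is fully substituted, with the methyl on C8, the side chain on C9 and the quaternary C10 next door, so both halves can be prepared as methylidene units (C8=CH2 and C9=CH2) hung on a ring A cyclohexanone. One ring-closing metathesis then makes the C8=C9 bond, closes the six-membered ring B and fixes the olefin position. Its substrate is a 2,3,3-trisubstituted cyclohexanone: C10 holds a methyl and a ketal-bearing alkenyl group installed by asymmetric conjugate addition, C5 holds a 3-methylbut-3-enyl chain. The C5 hydrogen and the C4 quaternary centre follow from one reductive methylation; the side chain is finished last.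

Key step: step 5

Assumption: the C5 epimers of 8, 9 and 10 are carried on together (the 2,3-trans isomer is drawn) because C5 is made trigonal in step 6 and remade in step 8, and the carbene ligand enantiomer in step 2 is the one that gives S at C10. Atom labels C1–C20 follow labdane numbering.

Step 1
Reactants: 1 hex-5-yn-2-one
Product: 2 2-(but-3-yn-1-yl)-2-methyl-1,3-dioxolane
Conditions: HOCH2CH2OH, p-TsOH (cat.), benzene, reflux, Dean–Stark trap
Reagents that add atoms: ethylene glycol, OCCO
Why: Acid-catalysed ketalisation driven by azeotropic removal of water masks the ketone against i-Bu2AlH and the later carbanion chemistry, and the terminal alkyne is untouched.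

Step 2
Reactants: 2 2-(but-3-yn-1-yl)-2-methyl-1,3-dioxolane; 3 3-methylcyclohex-2-en-1-one
Product: 6 triethyl({(3S)-3-methyl-3-[4-(2-methyl-1,3-dioxolan-2-yl)but-1-en-2-yl]cyclohex-1-en-1-yl}oxy)silane, via alkenylalane 4 (not isolated), via aluminium enolate 5 (not isolated)
Conditions: i-Bu2AlH, Ni(dppp)Cl2 (3 mol %), THF, 0 → 22 °C; then 3, Cu(OTf)2 (5 mol %), chiral sulfonate-bearing imidazolinium salt (carbene precursor, 5 mol %), THF, −78 → −50 °C; then Et3SiOTf, −78 → 0 °C; Et3N, aq. NaHCO3
Reagents that add atoms: triethylsilyl trifluoromethanesulfonate, CC[Si](CC)(CC)OS(=O)(=O)C(F)(F)F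
Why: Nickel-catalysed α-selective hydroalumination places aluminium on the internal alkyne carbon, the chiral carbene–copper complex then transfers this alkenyl group to one enantiotopic face of the enone β-carbon (catalytic asymmetric conjugate addition, ligand control, C10 set as S), and the regiodefined aluminium enolate is captured on oxygen by the silyl triflate.

Step 3
Reactants: 6 triethyl({(3S)-3-methyl-3-[4-(2-methyl-1,3-dioxolan-2-yl)but-1-en-2-yl]cyclohex-1-en-1-yl}oxy)silane; 7 but-3-en-2-one (methyl vinyl ketone)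
Product: 8 (2R,3S)-3-methyl-3-[4-(2-methyl-1,3-dioxolan-2-yl)but-1-en-2-yl]-2-(3-oxobutyl)cyclohexan-1-one
Conditions: BF3·OEt2 (1.2 equiv), i-PrOH (1.2 equiv), CH2Cl2, −78 °C
Reagents that add atoms: none
Why: In this Mukaiyama–Michael addition C5 of the enol silane attacks the BF3-activated enone from the face opposite the larger alkenyl group on C10, which should favour the 2,3-trans isomer drawn, while i-PrOH takes up the silyl group.

Step 4
Reactants: 8 (2R,3S)-3-methyl-3-[4-(2-methyl-1,3-dioxolan-2-yl)but-1-en-2-yl]-2-(3-oxobutyl)cyclohexan-1-one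
Product: 9 (2R,3S)-3-methyl-2-(3-methylbut-3-en-1-yl)-3-[4-(2-methyl-1,3-dioxolan-2-yl)but-1-en-2-yl]cyclohexan-1-one
Conditions: Ph3PCH3Br (1.15 equiv), KN(SiMe3)2 (1.1 equiv), THF, −78 → 0 °C
Reagents that add atoms: methyltriphenylphosphonium bromide, C[P+](c1ccccc1)(c1ccccc1)c1ccccc1.[Br-]
Why: Wittig methylenation with about one equivalent of ylide should take the unhindered side-chain methyl ketone and leave the ring carbonyl, which is shielded by the branched C5 and the quaternary C10.

Step 5
Reactants: 9 (2R,3S)-3-methyl-2-(3-methylbut-3-en-1-yl)-3-[4-(2-methyl-1,3-dioxolan-2-yl)but-1-en-2-yl]cyclohexan-1-one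
Product: 10 (4aS,8aR)-4a,6-dimethyl-5-[2-(2-methyl-1,3-dioxolan-2-yl)ethyl]-3,4,4a,7,8,8a-hexahydronaphthalen-1(2H)-one
Conditions: second-generation Hoveyda–Grubbs catalyst, [1,3-bis(2,4,6-trimethylphenyl)imidazolidin-2-ylidene]dichloro(2-isopropoxybenzylidene)ruthenium (10 mol %, two portions), 1,4-benzoquinone (20 mol %), toluene (0.005 mol/L), 100 °C, argon sparge
Reagents that add atoms: none
Why: The catalyst exchanges its benzylidene for the more accessible C8 methylidene end, and the resulting ruthenium carbene on C8 undergoes intramolecular [2+2] cycloaddition to the C9=CH2 group followed by cycloreversion, which expels Ru=CH2 and, after turnover, ethylene. The closest known reaction type is ring-closing metathesis of two 1,1-disubstituted alkenes to a tetrasubstituted cyclohexene beside a quaternary carbon, run with carbene-ligated ruthenium catalysts. Ring B closes as a six-membered carbocycle by joining C8 to C9, the other ring atoms C5, C6, C7 and C10 being already connected. No stereocentre is created and C10 (S) is untouched; C5 may epimerise but is remade in step 8. The selectivity needed is cyclisation over dimerisation and over olefin migration, and it should be secured by the 1,6-spacing of the two alkenes, the fully substituted C10 that presses them together, high dilution, removal of ethylene and the quinone additive.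

Step 6
Reactants: 10 (4aS,8aR)-4a,6-dimethyl-5-[2-(2-methyl-1,3-dioxolan-2-yl)ethyl]-3,4,4a,7,8,8a-hexahydronaphthalen-1(2H)-one
Product: 12 (4aR)-4a,6-dimethyl-5-[2-(2-methyl-1,3-dioxolan-2-yl)ethyl]-2,3,4,4a,7,8-hexahydronaphthalen-1-yl trifluoromethanesulfonate, via bromomagnesium enolate 11 (not isolated)
Conditions: i-Pr2NMgBr (from EtMgBr and i-Pr2NH, 1.3 equiv), Et2O/THF, 23 °C, 12 h; then PhNTf2 (1.5 equiv), 23 → 40 °C
Reagents that add atoms: N-phenylbis(trifluoromethanesulfonimide), O=S(=O)(N(c1ccccc1)S(=O)(=O)C(F)(F)F)C(F)(F)F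
Why: In this thermodynamic enolate formation and O-sulfonylation the magnesium amide deprotonates reversibly, so the enolates should settle on the more substituted C4=C5 isomer, which PhNTf2 converts into the enol triflate, and C5 becomes trigonal here on purpose.

Step 7
Reactants: 12 (4aR)-4a,6-dimethyl-5-[2-(2-methyl-1,3-dioxolan-2-yl)ethyl]-2,3,4,4a,7,8-hexahydronaphthalen-1-yl trifluoromethanesulfonate
Product: 13 methyl (4aR)-4a,6-dimethyl-5-[2-(2-methyl-1,3-dioxolan-2-yl)ethyl]-2,3,4,4a,7,8-hexahydronaphthalene-1-carboxylate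
Conditions: Pd(PPh3)4 (10 mol %), CO (1 atm), MeOH, Et3N, DMF, 60 °C
Reagents that add atoms: carbon monoxide, [C-]#[O+]; methanol, CO
Why: Palladium-catalysed alkoxycarbonylation of an enol triflate proceeds by oxidative addition of zerovalent palladium into the C4–OTf bond, CO insertion and methanolysis of the acylpalladium to give the C4=C5 enoate.

Step 8
Reactants: 13 methyl (4aR)-4a,6-dimethyl-5-[2-(2-methyl-1,3-dioxolan-2-yl)ethyl]-2,3,4,4a,7,8-hexahydronaphthalene-1-carboxylate
Product: 15 methyl (1S,4aS,8aR)-1,4a,6-trimethyl-5-[2-(2-methyl-1,3-dioxolan-2-yl)ethyl]-1,2,3,4,4a,7,8,8a-octahydronaphthalene-1-carboxylate, via lithium ester enolate 14 (not isolated)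
Conditions: Li (2.2 equiv), t-BuOH (1.0 equiv), NH3/THF, −78 °C; then MeI (5 equiv), −78 → −33 °C
Reagents that add atoms: iodomethane, CI
Why: In this reductive alkylation of an α,β-unsaturated ester, electron transfer and protonation should place hydrogen on C5 axially, anti to the angular C10 methyl (trans ring fusion), and the C4 ester enolate is then methylated on its α face, away from the axial C10 methyl, so that the ester ends up axial (β) and the new methyl equatorial, both centres being substrate-controlled while the isolated C8=C9 olefin and the ketal are inert.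

Step 9
Reactants: 15 methyl (1S,4aS,8aR)-1,4a,6-trimethyl-5-[2-(2-methyl-1,3-dioxolan-2-yl)ethyl]-1,2,3,4,4a,7,8,8a-octahydronaphthalene-1-carboxylate
Product: 16 methyl (1S,4aS,8aR)-1,4a,6-trimethyl-5-(3-oxobutyl)-1,2,3,4,4a,7,8,8a-octahydronaphthalene-1-carboxylate
Conditions: aq. HCl (1 mol/L), THF, 23 °C
Reagents that add atoms: water, O
Why: Acid-catalysed ketal hydrolysis frees the C13 methyl ketone, and the neopentyl methyl ester and the tetrasubstituted olefin are inert to dilute acid at room temperature.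

Step 10
Reactants: 16 methyl (1S,4aS,8aR)-1,4a,6-trimethyl-5-(3-oxobutyl)-1,2,3,4,4a,7,8,8a-octahydronaphthalene-1-carboxylate
Product: 17 methyl (1S,4aS,8aR)-5-[(3E)-5-ethoxy-3-methyl-5-oxopent-3-en-1-yl]-1,4a,6-trimethyl-1,2,3,4,4a,7,8,8a-octahydronaphthalene-1-carboxylate
Conditions: (EtO)2P(O)CH2CO2Et, NaH, THF, 0 → 50 °C; chromatographic removal of the minor Z isomer
Reagents that add atoms: triethyl phosphonoacetate, CCOC(=O)CP(=O)(OCC)OCC
Why: In this Horner–Wadsworth–Emmons olefination, reversible addition of the stabilised phosphonate anion and elimination through the less crowded oxaphosphetane should favour the E enoate, with the ester trans to the larger C12 chain.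

Step 11
Reactants: 17 methyl (1S,4aS,8aR)-5-[(3E)-5-ethoxy-3-methyl-5-oxopent-3-en-1-yl]-1,4a,6-trimethyl-1,2,3,4,4a,7,8,8a-octahydronaphthalene-1-carboxylate
Product: 18 methyl (1S,4aS,8aR)-5-[(3E)-5-hydroxy-3-methylpent-3-en-1-yl]-1,4a,6-trimethyl-1,2,3,4,4a,7,8,8a-octahydronaphthalene-1-carboxylate
Conditions: i-Bu2AlH (2.2 equiv), CH2Cl2, −78 °C; aq. Rochelle salt
Reagents that add atoms: none
Why: In this low-temperature hydride reduction the exposed conjugated ethyl ester should be reduced in a 1,2-sense to the allylic alcohol, whereas the axial C4 methyl ester on a quaternary carbon is too hindered to react.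

Step 12
Reactants: 18 methyl (1S,4aS,8aR)-5-[(3E)-5-hydroxy-3-methylpent-3-en-1-yl]-1,4a,6-trimethyl-1,2,3,4,4a,7,8,8a-octahydronaphthalene-1-carboxylate
Product: 19 methyl (1S,4aS,8aR)-5-[(3E)-5-acetoxy-3-methylpent-3-en-1-yl]-1,4a,6-trimethyl-1,2,3,4,4a,7,8,8a-octahydronaphthalene-1-carboxylate (CNP0206695.1)
Conditions: Ac2O, pyridine, DMAP (cat.), CH2Cl2, 0 → 23 °C
Reagents that add atoms: acetic anhydride, CC(=O)OC(C)=O
Why: Nucleophile-catalysed O-acylation of the primary allylic alcohol gives the acetate without touching the olefins or the methyl ester.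

Compound list
1 | hex-5-yn-2-one | CC(=O)CCC#C | starting material
2 | 2-(but-3-yn-1-yl)-2-methyl-1,3-dioxolane | CC1(CCC#C)OCCO1 | intermediate
3 | 3-methylcyclohex-2-en-1-one | CC1=CC(=O)CCC1 | starting material
4 | [4-(2-methyl-1,3-dioxolan-2-yl)but-1-en-2-yl]bis(2-methylpropyl)alumane (α-alkenylalane) | C=C(CCC1(C)OCCO1)[Al](CC(C)C)CC(C)C | intermediate
5 | diisobutylaluminium enolate of (3S)-3-methyl-3-[4-(2-methyl-1,3-dioxolan-2-yl)but-1-en-2-yl]cyclohexanone, enolate double bond on the side of the quaternary carbon (C4=C5) | CC(C)C[Al](CC(C)C)OC1=C[C@@](C)(C(=C)CCC2(C)OCCO2)CCC1 | intermediate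
6 | triethyl({(3S)-3-methyl-3-[4-(2-methyl-1,3-dioxolan-2-yl)but-1-en-2-yl]cyclohex-1-en-1-yl}oxy)silane | CC[Si](CC)(CC)OC1=C[C@@](C)(C(=C)CCC2(C)OCCO2)CCC1 | intermediate
7 | but-3-en-2-one (methyl vinyl ketone) | CC(=O)C=C | starting material
8 | (2R,3S)-3-methyl-3-[4-(2-methyl-1,3-dioxolan-2-yl)but-1-en-2-yl]-2-(3-oxobutyl)cyclohexan-1-one | O=C1CCC[C@](C)(C(=C)CCC2(C)OCCO2)[C@H]1CCC(C)=O | intermediate
9 | (2R,3S)-3-methyl-2-(3-methylbut-3-en-1-yl)-3-[4-(2-methyl-1,3-dioxolan-2-yl)but-1-en-2-yl]cyclohexan-1-one | O=C1CCC[C@](C)(C(=C)CCC2(C)OCCO2)[C@H]1CCC(C)=C | intermediate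
10 | (4aS,8aR)-4a,6-dimethyl-5-[2-(2-methyl-1,3-dioxolan-2-yl)ethyl]-3,4,4a,7,8,8a-hexahydronaphthalen-1(2H)-one | O=C1CCC[C@]2(C)C(CCC3(C)OCCO3)=C(C)CC[C@@H]12 | intermediate
11 | bromomagnesium enolate of 10 with the double bond at the ring fusion (C4=C5), C10 unchanged | Br[Mg]OC1=C2CCC(C)=C(CCC3(C)OCCO3)[C@@]2(C)CCC1 | intermediate
12 | (4aR)-4a,6-dimethyl-5-[2-(2-methyl-1,3-dioxolan-2-yl)ethyl]-2,3,4,4a,7,8-hexahydronaphthalen-1-yl trifluoromethanesulfonate | O=S(=O)(OC1=C2CCC(C)=C(CCC3(C)OCCO3)[C@@]2(C)CCC1)C(F)(F)F | intermediate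
13 | methyl (4aR)-4a,6-dimethyl-5-[2-(2-methyl-1,3-dioxolan-2-yl)ethyl]-2,3,4,4a,7,8-hexahydronaphthalene-1-carboxylate | COC(=O)C1=C2CCC(C)=C(CCC3(C)OCCO3)[C@@]2(C)CCC1 | intermediate
14 | lithium methoxy{(4aS,8aR)-4a,6-dimethyl-5-[2-(2-methyl-1,3-dioxolan-2-yl)ethyl]-3,4,4a,7,8,8a-hexahydronaphthalen-1(2H)-ylidene}methanolate (C4 ester enolate, 5α-H) | [Li]OC(OC)=C1CCC[C@]2(C)C(CCC3(C)OCCO3)=C(C)CC[C@@H]12 | intermediate
15 | methyl (1S,4aS,8aR)-1,4a,6-trimethyl-5-[2-(2-methyl-1,3-dioxolan-2-yl)ethyl]-1,2,3,4,4a,7,8,8a-octahydronaphthalene-1-carboxylate | COC(=O)[C@@]1(C)CCC[C@]2(C)C(CCC3(C)OCCO3)=C(C)CC[C@@H]12 | intermediate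
16 | methyl (1S,4aS,8aR)-1,4a,6-trimethyl-5-(3-oxobutyl)-1,2,3,4,4a,7,8,8a-octahydronaphthalene-1-carboxylate | COC(=O)[C@@]1(C)CCC[C@]2(C)C(CCC(C)=O)=C(C)CC[C@@H]12 | intermediate
17 | methyl (1S,4aS,8aR)-5-[(3E)-5-ethoxy-3-methyl-5-oxopent-3-en-1-yl]-1,4a,6-trimethyl-1,2,3,4,4a,7,8,8a-octahydronaphthalene-1-carboxylate | COC(=O)[C@@]1(C)CCC[C@]2(C)C(CC/C(C)=C/C(=O)OCC)=C(C)CC[C@@H]12 | intermediate
18 | methyl (1S,4aS,8aR)-5-[(3E)-5-hydroxy-3-methylpent-3-en-1-yl]-1,4a,6-trimethyl-1,2,3,4,4a,7,8,8a-octahydronaphthalene-1-carboxylate | COC(=O)[C@@]1(C)CCC[C@]2(C)C(CC/C(C)=C/CO)=C(C)CC[C@@H]12 | intermediate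
19 | methyl (1S,4aS,8aR)-5-[(3E)-5-acetoxy-3-methylpent-3-en-1-yl]-1,4a,6-trimethyl-1,2,3,4,4a,7,8,8a-octahydronaphthalene-1-carboxylate (4β-CO2Me, 5α-H, 10β-CH3) | COC(=O)[C@@]1(C)CCC[C@]2(C)C(CC/C(C)=C/COC(C)=O)=C(C)CC[C@@H]12 | target

Total step count: 12 steps.
Longest linear sequence: 12 steps, from 1 to 19 (3 and 7 enter in steps 2 and 3).

Steps most likely to fail

Step 5. The ruthenium carbene may fail to engage the C9 alkene, which is shielded by quaternary C10, so that the diene is recovered, dimerises through the C8 alkene or suffers olefin migration. The fallback closes ring B by reductive carbonyl coupling instead of metathesis. It sets out from 9: NaBH4 in MeOH should give the C4 alcohol F1 (carbinol epimers, both usable), and t-BuMe2SiOTf with 2,6-lutidine the silyl ether F2. Ozonolysis of both methylidene groups (O3, CH2Cl2/MeOH, −78 °C, then Me2S) should give the C8,C9-diketone F3. McMurry coupling (TiCl3(DME)1.5, Zn–Cu couple, DME, reflux, slow addition) should then join the two carbonyl carbons to the tetrasubstituted cyclohexene F4. Bu4NF releases the bicyclic alcohol F5, and oxidation with Dess–Martin periodinane comes back to the route at 10.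

Step 6. Enolisation may stay on the C3 side or equilibrate incompletely, so that the triflate forms on the wrong side of C4. The fallback uses the C3 side on purpose. It sets out from 10, equilibrated with NaOMe in MeOH and taken on as the trans-fused epimer drawn. LiN(i-Pr)2 in THF at −78 °C should give the kinetic C3=C4 lithium enolate F6, PhNTf2 the C3=C4 enol triflate F7, and the carbonylation conditions of step 7 the C3=C4 enoate F8. Li/NH3 reduction of F8 leads to the same lithium ester enolate 14, and MeI then comes back to the route at 15. In this variant C5 is not remade, so its configuration has to come from the equilibrated ketone.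

Step 3. The Lewis acid may open the dioxolane or strip the silyl group from the crowded enol ether before C5 attacks the enone. The fallback is an anionic Michael addition without Lewis acid. It sets out from 6: MeLi in THF at 0 °C should release the regiodefined lithium enolate F9, which adds to 3-(trimethylsilyl)but-3-en-2-one at −78 °C to give the α-silyl 1,5-diketone F10 (silyl-bearing carbon as a mixture). Brief treatment with NaOMe in MeOH at 0 °C removes the silyl group and comes back to the route at 8.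

Further compounds
F1 | step 5 | (2R,3S)-3-methyl-2-(3-methylbut-3-en-1-yl)-3-[4-(2-methyl-1,3-dioxolan-2-yl)but-1-en-2-yl]cyclohexan-1-ol (C1 carbinol epimers) | OC1CCC[C@](C)(C(=C)CCC2(C)OCCO2)[C@H]1CCC(C)=C
F2 | step 5 | tert-butyldimethylsilyl ether of F1 | CC(C)(C)[Si](C)(C)OC1CCC[C@](C)(C(=C)CCC2(C)OCCO2)[C@H]1CCC(C)=C
F3 | step 5 | silyl ether diketone, 1-[(1S,2R)-3-(tert-butyldimethylsilyloxy)-1-methyl-2-(3-oxobutyl)cyclohexyl]-3-(2-methyl-1,3-dioxolan-2-yl)propan-1-one | CC(C)(C)[Si](C)(C)OC1CCC[C@](C)(C(=O)CCC2(C)OCCO2)[C@H]1CCC(C)=O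
F4 | step 5 | tert-butyldimethylsilyl ether of the bicyclic C4 alcohol with the C8=C9 olefin (4aS,8aR) | CC(C)(C)[Si](C)(C)OC1CCC[C@]2(C)C(CCC3(C)OCCO3)=C(C)CC[C@@H]12
F5 | step 5 | (4aS,8aR)-4a,6-dimethyl-5-[2-(2-methyl-1,3-dioxolan-2-yl)ethyl]-1,2,3,4,4a,7,8,8a-octahydronaphthalen-1-ol | OC1CCC[C@]2(C)C(CCC3(C)OCCO3)=C(C)CC[C@@H]12
F6 | step 6 | kinetic lithium enolate of 10 with the C3=C4 double bond (4aS,8aR) | [Li]OC1=CCC[C@]2(C)C(CCC3(C)OCCO3)=C(C)CC[C@@H]12
F7 | step 6 | (4aS,8aR)-4a,6-dimethyl-5-[2-(2-methyl-1,3-dioxolan-2-yl)ethyl]-3,4,4a,7,8,8a-hexahydronaphthalen-1-yl trifluoromethanesulfonate | O=S(=O)(OC1=CCC[C@]2(C)C(CCC3(C)OCCO3)=C(C)CC[C@@H]12)C(F)(F)F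
F8 | step 6 | methyl (4aS,8aR)-4a,6-dimethyl-5-[2-(2-methyl-1,3-dioxolan-2-yl)ethyl]-3,4,4a,7,8,8a-hexahydronaphthalene-1-carboxylate | COC(=O)C1=CCC[C@]2(C)C(CCC3(C)OCCO3)=C(C)CC[C@@H]12
F9 | step 3 | lithium (3S)-3-methyl-3-[4-(2-methyl-1,3-dioxolan-2-yl)but-1-en-2-yl]cyclohex-1-en-1-olate | [Li]OC1=C[C@@](C)(C(=C)CCC2(C)OCCO2)CCC1
F10 | step 3 | (2R,3S)-3-methyl-3-[4-(2-methyl-1,3-dioxolan-2-yl)but-1-en-2-yl]-2-[3-oxo-2-(trimethylsilyl)butyl]cyclohexan-1-one | O=C1CCC[C@](C)(C(=C)CCC2(C)OCCO2)[C@H]1CC(C(C)=O)[Si](C)(C)C
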